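The earlier runs and the new flask were generated by integration for substances that don't exist; the scatter is artificial.

Late times came first. Starting material turns into target over free catalyst, and at 12 min the blue run still held 39.1 mM of its 80.0 mM, yet its readings had slowed.

| setting | blue | ochre | grey | violet |
|---|---|---|---|---|
| starting material | 80.0 mM | 40.0 mM | 80.0 mM | 240 mM |
| free catalyst | 2.40 mM | 2.40 mM | 4.80 mM | 4.80 mM |
| time |  |  |  | 12 min |

| run | time / min | [starting material] / mM |
|---|---|---|
| blue run | 0.48 | 74.2 |
| blue run | 0.76 | 71.3 |
| blue run | 1.2 | 65.9 |
| blue run | 1.9 | 61.7 |
| blue run | 3.0 | 55.5 |
| blue run | 4.8 | 49.6 |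
| blue run | 7.6 | 44.4 |
| blue run | 12 | 39.1 |
| ochre run | 0.48 | 36.4 |
| ochre run | 0.76 | 34.7 |
| ochre run | 1.2 | 32.9 |
| ochre run | 1.9 | 30.1 |
| ochre run | 3.0 | 27.9 |
| ochre run | 4.8 | 24.4 |
| ochre run | 7.6 | 21.6 |
| ochre run | 12 | 19.5 |
| grey run | 0.48 | 68.7 |
| grey run | 0.76 | 65.1 |
| grey run | 1.2 | 59.3 |
| grey run | 1.9 | 53.1 |
| grey run | 3.0 | 46.4 |
| grey run | 4.8 | 40.8 |
| grey run | 7.6 | 34.8 |
| grey run | 12 | 30.2 |

(scatter of a reading: 0.4 mM)

- Overall: starting material -> target, with free catalyst as catalyst.
- Constant volume, constant temperature.
- An order is taken over about fifteen percent of the charge, up and down.

- order of the initial rate in [free catalyst], near the charge of the blue run, the rate being that where two percent of its starting material are target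
- order of the initial rate in [starting material], near the charge of the blue run, the rate being that where two percent of its starting material are target (one fixed amount of target, the same in the runs compared)
- the ochre run starts with 40.0 mM less of starting material than the blue run, and with no target. Compared where both hold the same amount of starting material, once fifteen percent of what the ochre run was charged with has turned into target, is the ochre run faster, slower or alike (within a tenth)?
- starting material in the violet run at 12 min, as a share of the starting material charged
- which of these the readings show (the catalyst dies in pairs / the substrate ties up the catalyst / nothing beyond the main steps / two substrates go astray together / the product decays)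

I followed one molecule of starting material and asked for its chance of turning per minute, at two moments of the blue run. Over the first 0.48 min, the fall of c(starting material) from 80.0 mM to 74.2 mM gave 0.157 min⁻¹. Between 7.6 min and 12 min, the fall of c(starting material) from 44.4 mM to 39.1 mM gave 0.0289 min⁻¹. The late chance was therefore smaller than the early one, a ratio of 0.184.

Was that fall tied to the amount of starting material? The ochre run, charged with 40.0 mM, kept 48.8% of its charge at 12 min and the blue run kept 48.9% of its own, so I treated each molecule's chance as independent of its neighbours, first order in starting material with a coefficient that falls in time, and read the fall as belonging to the catalyst.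

I therefore carried one quantity: the exposure, ln(charge over what is left), which sums a molecule's chances up to a given time. For the grey run at 12 min, with 4.80 mM of free catalyst, it was 0.974. The violet run has that catalyst charge, 4.80 mM, so I expected it to keep 37.8% of its 240 mM.

The forecast gave orders of 1 (0.93 to 1.05) in free catalyst and 1.08 (1 to 1.13) in starting material, the ochre run faster, and 38% (36.5% to 41%) for the violet run. Its verdict was that the catalyst dies in pairs, which it called “second-order catalyst death”.

The violet run kept 38.2%, the ochre run was faster, the order in starting material was 1.1, and the readings showed that the catalyst dies in pairs.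

    2 free catalyst ⇌ catalyst dimer, settled at all times (120.0 L mol⁻¹)
    free catalyst + starting material → target + free catalyst (115.8 L mol⁻¹ min⁻¹)
    2 free catalyst → 2 spent catalyst (232.2 L mol⁻¹ min⁻¹)

The forecast parted from this on the order in free catalyst, 0.79 against 1: twice the catalyst charge gave the grey run 1.7 times the early rate of the blue run. Beside the 0.974 of the grey run, the exposure of the blue run at 12 min was 0.716; applied to the ochre charge it leaves 19.5 mM, and the ochre run read 19.5 mM.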